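## Retrosynthetic overview

1. Endgame: the C20 aldehyde comes from a silyl-protected C20 alcohol. The ready-made butenolide is attached by an sp3–sp2 cross-coupling at C12–C13, and C8=C17 comes from a C8 ketone. This leads back to a trans-decalone carrying C19–OH, C20–OSi and a two-carbon ester arm on C9.
2. Key disconnection: ring A is cut at C1–C2 and C3–C4. The C2–C3 unit is vinyltriphenylphosphonium bromide. Its partner is a monocyclic (ring B) ketone with a C1 formyl group on C10 and a C4–C19 epoxide on C5. Reductive epoxide opening, radical addition, radical-to-ylide crossover and intramolecular Wittig closure run in one flask and leave only a C1=C2 alkene.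
3. Enabling feature: in ring A the unfunctionalised C2–C3 unit lies between C1 and C4. C1 is a CH2 on the quaternary, non-enolisable C10, so it can be a formyl group. C4 is a quaternary carbon bearing the oxygenated C19, so C4–C19 can be an epoxide that opens to a tertiary C4 radical. Both groups hang on the C5–C10 bond of ring B.
4. Ring B is the six-membered ring of (1R)-(−)-myrtenol. Its CMe2 bridge (temporary cyclobutane, C4–C7 bond) directs the C10 quaternary centre, limits enolisation to C9, and stores C5 together with C4, C18 and C19.
5. Order of rings: ring B (chiral pool, with the temporary cyclobutane), then ring A (key step), then the butenolide (made separately and attached late).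

Key step: step 8

Remark (numbering): labdane numbering is used. Ring A is C1–C5 and C10; ring B is C5–C10. C11–C12 is the chain on C9, C13–C16 the butenolide and C17 the methylene carbon on C8. C18 (CH3) and C19 (CH2O) sit on C4, and C20 sits on C10. α and β mean below and above the plane with ring A drawn left and C10 above C5. The target has 5β-H, 9β-H (C11 α, equatorial), C20 α (axial), C19 α (axial) and C18 β (equatorial). This is (4R,5R,9R,10R), the ent-labdane series.

Remark (pinane intermediates): the carbonyl carbon is C8, its non-bridgehead neighbour is C9, and the next carbon is C10. The bridgeheads are C5 (next to C10) and C7 (next to C8). The CH2 bridge is C6 and the CMe2 bridge is C4. TBDPS = tert-butyldiphenylsilyl.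

Assumption: commercial (1R)-(−)-myrtenol is taken as enantiomerically pure. Its (1R,5S) configuration maps onto 5β-H.

## Route

Step 1
Reactants: 1 (1R,5S)-(−)-myrtenol
Product: 2 myrtenyl TBDPS ether
Conditions: TBDPSCl, imidazole, DMF, rt
Reagents that add atoms: tert-butyl(chloro)diphenylsilane, CC(C)(C)[Si](Cl)(c1ccccc1)c1ccccc1
Why: Imidazole-promoted silyl ether formation on a primary allylic alcohol installs an acid- and base-stable group that carries O20 to the end of the route and touches no stereocentre.

Step 2
Reactants: 2 myrtenyl TBDPS ether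
Product: 3 silyloxy-verbenone (C8 ketone conjugated with C9=C10)
Conditions: CrO3, 3,5-dimethylpyrazole, CH2Cl2, −20 °C
Reagents that add atoms: chromium trioxide, O=[Cr](=O)=O
Why: Allylic oxidation with the CrO3–dimethylpyrazole complex, the standard pinene-to-verbenone conversion, should attack the ring allylic CH2 (C8) because the other ring allylic position is a bridgehead and the CH2OSi group is shielded by TBDPS, and both bridgehead centres stay untouched.

Step 3
Reactants: 3 silyloxy-verbenone; 4 vinylmagnesium bromide
Product: 6 vinyl ketone (C10 quaternary; vinyl β and anti to the CMe2 bridge; CH2OTBDPS α), via magnesium enolate 5 (not isolated)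
Conditions: CuBr·SMe2 (cat.), THF, −40 to 0 °C; then 1 M HCl
Reagents that add atoms: none
Why: Copper-catalysed conjugate addition of a Grignard reagent, precedented on verbenone, creates quaternary C10, and the CMe2 bridge blocks the α face so that vinyl (future C1) enters β and C20 ends up cis to C4 as the target requires.

Step 4
Reactants: 6 vinyl ketone; 7 ethyl bromoacetate
Product: 9 pinane keto ester (C9 arm β and anti to the CMe2 bridge; provisional C9 configuration), via lithium enolate 8 (not isolated)
Conditions: LDA, THF, −78 °C; then 7, DMPU, −78 to −20 °C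
Reagents that add atoms: none
Why: Kinetic enolate alkylation is regiospecific because the other α position (C7) is a bridgehead that cannot enolise (Bredt's rule), the reactive bromoacetate should enter anti to the CMe2 bridge, and the resulting C9 configuration is corrected in step 5.

Step 5
Reactants: 9 pinane keto ester
Product: 12 isopropenyl keto ester (monocyclic ring B; C11 α equatorial; 5β-H), via iodo silyl enol ether 10 (not isolated), via iodo ketone 11 (not isolated)
Conditions: Me3SiI, CH2Cl2, −40 to 0 °C; aqueous work-up; then DBU, toluene, 80 °C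
Reagents that add atoms: none
Why: Iodotrimethylsilane-induced opening of a cyclobutyl ketone (known for nopinone) silylates the carbonyl oxygen, breaks the strained C7–C4 bond that overlaps with the carbonyl π system and traps the tertiary C4 cation as iodide, after which DBU should effect E2 elimination toward a methyl group (C5–H is shielded by quaternary C10) and equilibrate C9 through the enolate to the equatorial α arm, while C5 and C10 are untouched.

Step 6
Reactants: 12 isopropenyl keto ester
Product: 13 vinyl epoxide (both C4 epimers)
Conditions: mCPBA, CH2Cl2, 0 °C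
Reagents that add atoms: 3-chloroperbenzoic acid, OOC(=O)c1cccc(Cl)c1
Why: Prilezhaev epoxidation prefers the electron-richer 1,1-disubstituted isopropenyl alkene over the neopentyl monosubstituted vinyl group, and the mixture of C4 epimers is inconsequential because step 8 planarises C4.

Step 7
Reactants: 13 vinyl epoxide
Product: 15 epoxy aldehyde (C1 formyl on C10), via secondary ozonide 14 (not isolated)
Conditions: O3, CH2Cl2, −78 °C; then Me2S, −78 °C to rt
Reagents that add atoms: ozone, [O-][O+]=O
Why: Ozonolysis with reductive work-up cleaves the only remaining alkene to the non-enolisable C1 aldehyde, while epoxide, ketone, ester and silyl ether are inert and no stereocentre is affected.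

Step 8
Reactants: 15 epoxy aldehyde; 16 vinyltriphenylphosphonium bromide
Product: 19 hydroxy octalone (ring A closed; C1=C2; C19–OH free and axial), via titanoxy ylide 17 (not isolated), via titanium alkoxide 18 (not isolated)
Conditions: Cp2TiCl2, Mn dust, THF, rt (forms Cp2TiCl); slow addition to 15 and excess 16 in THF/CH2Cl2, rt; then 1 M HCl
Reagents that add atoms: none
Why: Proposed new method: Cp2TiCl (trivalent titanium) opens the 2,2-disubstituted epoxide homolytically at its tertiary C–O bond (strain release), the nucleophilic tertiary C4 radical adds to the CH2 terminus of the cationic acceptor 16 (C3–C4 bond), a second Cp2TiCl reduces the electrophilic α-phosphonio radical to ylide 17, and 17 olefinates the neighbouring C1 formyl group (C1–C2 bond) with loss of Ph3PO. The closest known reaction types are titanocene-mediated reductive epoxide opening with Giese trapping, the photoredox conjunctive olefination that merges an alkyl radical, a vinylphosphonium salt and an aldehyde through the same radical-to-ylide crossover, and the vinylphosphonium Michael/Wittig annulation (Schweizer reagent); new is their union with titanocene as the only reductant. Ring A is the only ring closed, by 6-exo-trig attack of ylide carbon C2 on the C1 carbonyl and collapse of the oxaphosphetane, which can only give the endocyclic cis C1=C2 alkene. C4 is the only new stereocentre: both epoxide epimers converge on one planar radical, A(1,3)-type strain should keep the bulky CH2OTiCp2Cl arm eclipsed with C5–H and the methyl group turned inward, and 16 should approach anti to quaternary C10, which after rotation and closure places C19 axial (cis to C20) and C18 equatorial. The step needs radical capture by 16 rather than reduction or disproportionation (secured by polarity match and excess 16) and olefination of the aldehyde rather than the C8 ketone (six-membered against bridged seven-membered closure, a more electrophilic carbonyl, and an ylide less basic than a ketone or ester enolate in an aprotic medium). It also frees C19–OH alone, which differentiates C19 from the silylated C20.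

Step 9
Reactants: 19 hydroxy octalone
Product: 20 hydroxy decalone (trans-decalin)
Conditions: H2 (1 atm), Pd/C, EtOAc, rt
Reagents that add atoms: none
Why: Heterogeneous hydrogenation of the only C=C bond (cis-disubstituted C1=C2) removes the trace of the annulation, forms no stereocentre, and leaves ketone, ester and silyl ether intact.

Step 10
Reactants: 20 hydroxy decalone
Product: 21 exo-methylene hydroxy ester
Conditions: Zn, CH2Br2, TiCl4, THF, 0 °C; then 20, CH2Cl2, rt
Reagents that add atoms: dibromomethane, BrCBr
Why: Takai–Lombardo methylenation is non-basic, so the hindered enolisable C8 ketone should be olefinated without epimerising C9, without touching the ester and without generating a C19 alkoxide that could trigger silyl migration from O20, and C9 is configurationally frozen afterwards.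

Step 11
Reactants: 21 exo-methylene hydroxy ester
Product: 22 C12,C19-diol
Conditions: LiAlH4, Et2O, 0 °C; aqueous work-up
Reagents that add atoms: none
Why: Hydride reduction of the ester gives the primary C12 alcohol, while the alkene and the hindered TBDPS ether are inert at this temperature and no stereocentre is touched.

Step 12
Reactants: 22 C12,C19-diol
Product: 23 C12 iodo alcohol
Conditions: PPh3, I2, imidazole (premixed), CH2Cl2, 0 °C
Reagents that add atoms: iodine, II
Why: Appel-type iodination discriminates the two primary alcohols because SN2 displacement of the alkoxyphosphonium ion is fast at unhindered C12 and practically impossible at the neopentyl axial C19, and premixing leaves no free iodine to attack the exocyclic alkene.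

Step 13
Reactants: 23 C12 iodo alcohol
Product: 24 iodo acetate
Conditions: Ac2O, pyridine, DMAP (cat.), CH2Cl2, rt
Reagents that add atoms: acetic anhydride, CC(=O)OC(C)=O
Why: DMAP-catalysed acetylation installs the C19 acetate of the target on the only free hydroxyl group.

Step 14
Reactants: 25 furan-2(5H)-one
Product: 27 3-bromofuran-2(5H)-one, via dibromolactone 26 (not isolated)
Conditions: Br2, CH2Cl2, reflux; then Et3N, 0 °C
Reagents that add atoms: bromine, BrBr
Why: Bromine addition to the butenolide alkene followed by amine-induced E1cB loss of HBr (removal of the acidic α-H, loss of the β-bromide) is the known halogenation–dehydrohalogenation route to the α-bromobutenolide.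

Step 15
Reactants: 24 iodo acetate; 27 3-bromofuran-2(5H)-one
Product: 29 silyl-protected butenolide, via alkylzinc iodide 28 (not isolated)
Conditions: Zn dust, LiCl, THF, 40 °C; then 27, Pd(OAc)2 (cat.), SPhos, THF, rt
Reagents that add atoms: none
Why: In this Negishi sp3–sp2 cross-coupling, LiCl-assisted zinc insertion gives an alkylzinc iodide that tolerates acetate, silyl ether and alkene, and zerovalent palladium formed from Pd(OAc)2 and SPhos should couple it with the electron-poor alkenyl bromide faster than β-hydride elimination, forming C12–C13 without touching any stereocentre.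

Step 16
Reactants: 29 silyl-protected butenolide
Product: 30 C20 alcohol
Conditions: HF·pyridine, pyridine, THF, 0 °C to rt
Reagents that add atoms: none
Why: Fluoride-mediated desilylation in a buffered, weakly acidic medium frees C20–OH while sparing the acetate, the base-sensitive butenolide and the exocyclic alkene, and avoids base-induced acetyl migration from O19 to O20.

Step 17
Reactants: 30 C20 alcohol
Product: 31 target CNP0109410.1
Conditions: Dess–Martin periodinane, CH2Cl2, rt
Reagents that add atoms: none
Why: Dess–Martin oxidation converts the neopentyl primary alcohol into the C20 aldehyde under neutral conditions, and this aldehyde sits on quaternary C10 and cannot epimerise.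

## Compound list

1 | (1R,5S)-(−)-myrtenol, (6,6-dimethylbicyclo[3.1.1]hept-2-en-2-yl)methanol | OCC1=CC[C@H]2C[C@@H]1C2(C)C | starting material
2 | TBDPS ether of 1 (bridgeheads as in 1) | CC(C)(C)[Si](OCC1=CC[C@H]2C[C@@H]1C2(C)C)(c1ccccc1)c1ccccc1 | intermediate
3 | 4-(TBDPS-oxymethyl)-6,6-dimethylbicyclo[3.1.1]hept-3-en-2-one (bridgeheads as in 1) | O=C1C=C(CO[Si](c2ccccc2)(c2ccccc2)C(C)(C)C)[C@@H]2C[C@H]1C2(C)C | intermediate
4 | vinylmagnesium bromide | C=C[Mg]Br | starting material
5 | bromomagnesium C8–C9 enolate of 6 | Br[Mg]OC1=C[C@@](C=C)(CO[Si](c2ccccc2)(c2ccccc2)C(C)(C)C)[C@@H]2C[C@H]1C2(C)C | intermediate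
6 | 4-(TBDPS-oxymethyl)-4-vinyl-6,6-dimethylbicyclo[3.1.1]heptan-2-one; vinyl anti, CH2OTBDPS syn to the CMe2 bridge | O=C1C[C@@](C=C)(CO[Si](c2ccccc2)(c2ccccc2)C(C)(C)C)[C@@H]2C[C@H]1C2(C)C | intermediate
7 | ethyl bromoacetate | CCOC(=O)CBr | starting material
8 | lithium C8–C9 enolate of 6 | [Li]OC1=C[C@@](C=C)(CO[Si](c2ccccc2)(c2ccccc2)C(C)(C)C)[C@@H]2C[C@H]1C2(C)C | intermediate
9 | 3-(ethoxycarbonylmethyl) derivative of 6; C9 arm β, anti to the CMe2 bridge | O=C1[C@H](CC(=O)OCC)[C@@](C=C)(CO[Si](c2ccccc2)(c2ccccc2)C(C)(C)C)[C@@H]2C[C@H]1C2(C)C | intermediate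
10 | ring-opened C7=C8 trimethylsilyl enol ether with 2-iodopropan-2-yl on C5 (C11 β) | C[Si](C)(C)OC1=CC[C@H](C(C)(C)I)[C@](C=C)(CO[Si](c2ccccc2)(c2ccccc2)C(C)(C)C)[C@H]1CC(=O)OCC | intermediate
11 | cyclohexanone with 2-iodopropan-2-yl on C5 (C11 β) | O=C1CC[C@H](C(C)(C)I)[C@](C=C)(CO[Si](c2ccccc2)(c2ccccc2)C(C)(C)C)[C@H]1CC(=O)OCC | intermediate
12 | ring B ketone: C5 isopropenyl (5β-H), C10 vinyl (β) and CH2OTBDPS (α), C9 CH2CO2Et (α, equatorial) | O=C1CC[C@H](C(C)=C)[C@](C=C)(CO[Si](c2ccccc2)(c2ccccc2)C(C)(C)C)[C@@H]1CC(=O)OCC | intermediate
13 | C4–C19 epoxide of 12 (both C4 epimers) | O=C1CC[C@H](C2(C)CO2)[C@](C=C)(CO[Si](c2ccccc2)(c2ccccc2)C(C)(C)C)[C@@H]1CC(=O)OCC | intermediate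
14 | 1,2,4-trioxolane from the vinyl group of 13 | O=C1CC[C@H](C2(C)CO2)[C@](C2OCOO2)(CO[Si](c2ccccc2)(c2ccccc2)C(C)(C)C)[C@@H]1CC(=O)OCC | intermediate
15 | epoxy aldehyde: as 13 with C1 formyl in place of vinyl | O=C1CC[C@H](C2(C)CO2)[C@](C=O)(CO[Si](c2ccccc2)(c2ccccc2)C(C)(C)C)[C@@H]1CC(=O)OCC | intermediate
16 | vinyltriphenylphosphonium bromide | C=C[P+](c1ccccc1)(c1ccccc1)c1ccccc1.[Br-] | starting material
17 | open-chain ylide: C4 quaternary (CH3, CH2OTiCp2Cl, CH2CH=PPh3), C1 formyl still present | O=C1CC[C@H]([C@](C)(CO[Ti](Cl)(C2C=CC=C2)C2C=CC=C2)CC=P(c2ccccc2)(c2ccccc2)c2ccccc2)[C@](C=O)(CO[Si](c2ccccc2)(c2ccccc2)C(C)(C)C)[C@@H]1CC(=O)OCC | intermediate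
18 | O19-titanium (Cp2TiCl) alkoxide of 19 | O=C1CC[C@@H]2[C@](C)(CO[Ti](Cl)(C3C=CC=C3)C3C=CC=C3)CC=C[C@@]2(CO[Si](c3ccccc3)(c3ccccc3)C(C)(C)C)[C@@H]1CC(=O)OCC | intermediate
19 | trans-fused octalone: C1=C2, C4 (β-CH3, α-CH2OH axial), 5β-H, C10 α-CH2OTBDPS, C8 ketone, C9 α-CH2CO2Et | O=C1CC[C@@H]2[C@](C)(CO)CC=C[C@@]2(CO[Si](c3ccccc3)(c3ccccc3)C(C)(C)C)[C@@H]1CC(=O)OCC | intermediate
20 | 1,2-dihydro derivative of 19 (trans-decalone) | O=C1CC[C@@H]2[C@](C)(CO)CCC[C@@]2(CO[Si](c3ccccc3)(c3ccccc3)C(C)(C)C)[C@@H]1CC(=O)OCC | intermediate
21 | 8(17)-methylene analogue of 20 | C=C1CC[C@@H]2[C@](C)(CO)CCC[C@@]2(CO[Si](c3ccccc3)(c3ccccc3)C(C)(C)C)[C@@H]1CC(=O)OCC | intermediate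
22 | C12,C19-diol | C=C1CC[C@@H]2[C@](C)(CO)CCC[C@@]2(CO[Si](c3ccccc3)(c3ccccc3)C(C)(C)C)[C@@H]1CCO | intermediate
23 | C12 iodide with free C19–OH | C=C1CC[C@@H]2[C@](C)(CO)CCC[C@@]2(CO[Si](c3ccccc3)(c3ccccc3)C(C)(C)C)[C@@H]1CCI | intermediate
24 | C12 iodide, C19 acetate | C=C1CC[C@@H]2[C@](C)(COC(C)=O)CCC[C@@]2(CO[Si](c3ccccc3)(c3ccccc3)C(C)(C)C)[C@@H]1CCI | intermediate
25 | furan-2(5H)-one | O=C1OCC=C1 | starting material
26 | 3,4-dibromodihydrofuran-2(3H)-one (racemic) | O=C1OCC(Br)C1Br | intermediate
27 | 3-bromofuran-2(5H)-one | O=C1OCC=C1Br | intermediate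
28 | C12 alkylzinc iodide from 24 | C=C1CC[C@@H]2[C@](C)(COC(C)=O)CCC[C@@]2(CO[Si](c3ccccc3)(c3ccccc3)C(C)(C)C)[C@@H]1CC[Zn]I | intermediate
29 | O20-TBDPS ether of 30 | C=C1CC[C@@H]2[C@](C)(COC(C)=O)CCC[C@@]2(CO[Si](c3ccccc3)(c3ccccc3)C(C)(C)C)[C@@H]1CCC1=CCOC1=O | intermediate
30 | 19-acetoxy-20-hydroxy-ent-labda-8(17),13-dien-16,15-olide | C=C1CC[C@@H]2[C@](C)(COC(C)=O)CCC[C@@]2(CO)[C@@H]1CCC1=CCOC1=O | intermediate
31 | CNP0109410.1, 19-acetoxy-20-oxo-ent-labda-8(17),13-dien-16,15-olide, (4R,5R,9R,10R) | C=C1CC[C@@H]2[C@](C)(COC(C)=O)CCC[C@@]2(C=O)[C@@H]1CCC1=CCOC1=O | target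

## Step count and risks

Total step count: 17. Longest linear sequence: 16 (steps 1–13 and 15–17).

### Step 8 (new method)

- **Process at risk:** the tertiary radical may be reduced or disproportionate before it is trapped. The ylide may add to further 16 instead of closing the ring. Facial selectivity at C4 may be poor.
- **Fallback (polar, known chemistry):** it sets out from 15 and comes back at 19. A Meinwald rearrangement (BF3·OEt2, CH2Cl2, −78 °C) turns the epoxide into the α-branched dialdehyde F1. KOtBu in THF deprotonates its only enolisable formyl group. The enolate adds to 16, and the resulting ylide closes ring A on the C1 aldehyde (vinylphosphonium Michael/Wittig annulation) to give the octalone C19-aldehyde F2. A(1,3) strain in the enolate (C5–H eclipsing C4=C19) and approach anti to C10 are expected to give the same C4 configuration. LiAlH(OtBu)3 at −78 °C should then reduce the aldehyde in preference to the ketone and give 19.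

### Step 5

- **Process at risk:** regiocontrol in the elimination may be lost (proton loss from C5 instead of from a methyl group). The tertiary cation may be captured by the neighbouring vinyl group.
- **Fallback (solvolysis and syn-elimination instead of E2):** it sets out from 9 and comes back at 12. After the same Me3SiI opening to 11, silver-assisted solvolysis (AgNO3, 2,6-lutidine, aqueous acetone) gives the tertiary alcohol F3. Burgess reagent (toluene, 50 °C) should take a methyl hydrogen for steric and statistical reasons and give the 9-epi isopropenyl ketone F4. Brief DBU treatment equilibrates C9 and gives 12.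

### Step 4

- **Process at risk:** SN2 alkylation at the enolate carbon next to quaternary C10 may be sluggish, with competing O-alkylation or proton transfer.
- **Fallback (radical instead of SN2):** it sets out from 6 and comes back at 9. LDA then Me3SiCl gives the trimethylsilyl enol ether F5. Photoredox alkylation with 7 (Ir(ppy)3, blue light, MeCN) adds the electrophilic CH2CO2Et radical to the electron-rich carbon C9 anti to the CMe2 bridge. Oxidation of the α-siloxy radical and loss of silicon give 9.

## Further compounds

F1 | step 8 | dialdehyde from Meinwald rearrangement of 15 (C4–H, both epimers) | O=C1CC[C@H](C(C)C=O)[C@](C=O)(CO[Si](c2ccccc2)(c2ccccc2)C(C)(C)C)[C@@H]1CC(=O)OCC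
F2 | step 8 | C19-aldehyde analogue of 19 | O=C1CC[C@@H]2[C@](C)(C=O)CC=C[C@@]2(CO[Si](c3ccccc3)(c3ccccc3)C(C)(C)C)[C@@H]1CC(=O)OCC
F3 | step 5 | tertiary alcohol, 2-hydroxypropan-2-yl on C5 (C11 β) | O=C1CC[C@H](C(C)(C)O)[C@](C=C)(CO[Si](c2ccccc2)(c2ccccc2)C(C)(C)C)[C@H]1CC(=O)OCC
F4 | step 5 | 9-epimer of 12 | O=C1CC[C@H](C(C)=C)[C@](C=C)(CO[Si](c2ccccc2)(c2ccccc2)C(C)(C)C)[C@H]1CC(=O)OCC
F5 | step 4 | C8–C9 trimethylsilyl enol ether of 6 | C[Si](C)(C)OC1=C[C@@](C=C)(CO[Si](c2ccccc2)(c2ccccc2)C(C)(C)C)[C@@H]2C[C@H]1C2(C)C
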